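**Retrosynthetic overview**

1. Target (2S; both chain alkenes E): the phenol is unmasked last, the C3=C4 alkene is made by reduction and dehydration of a C4 ketone, and the CO2H comes from a CH2OH group. This leads back to a (2S)-2,2-disubstituted chroman-4-one.
2. Key disconnection C2–C1' (C1' = the chain CH2 bonded to C2): copper-catalysed enantioselective 1,4-addition of the complete C16 homoallylic Grignard reagent to a 2-methyl-4H-chromen-4-one. The enabling feature is the γ-pyrone ring O1–C2=C3–C4(=O)–C4a–C8a, in which C2 is the β-carbon of a vinylogous ester. The C3=C4 alkene of the target is what remains of that C4 carbonyl, and C1' lies two carbons from the C3'=C4' alkene, so it can be a stable primary Grignard carbon.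
3. Chromone: from 2,3-dimethylhydroquinone by C-acetylation, Claisen condensation/cyclodehydration and O-silylation.
4. C16 bromide: Horner–Wadsworth–Emmons olefination of pent-4-ynal (E-C7'=C8'), ester to CH2OTBS, then the alkyne is turned into the E-trisubstituted homoallylic alcohol by Zr-catalysed carboalumination/oxirane opening, then Appel bromination.
5. Ring order: the benzene ring is bought; the pyranone ring is the only ring formed (step 2, before the union); the key step closes no ring.

Key step: step 10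

Remark: the sense of induction of the copper catalyst in step 10 cannot be predicted with certainty, so the ligand enantiomer that delivers the alkyl group to the Si face of C2 is taken to be chosen after a screen with a simple primary Grignard reagent; 2,3-dimethylhydroquinone, triethyl phosphonoacetate, 5-bromo-2-methylpent-2-ene and pent-4-ynal are taken as commercial.

**Route**

Step 1
Reactants: 1 2,3-dimethylbenzene-1,4-diol
Product: 2 1-(2,5-dihydroxy-3,4-dimethylphenyl)ethan-1-one
Conditions: AcOH, BF3·OEt2 (excess), 100 °C; aq. NaOAc work-up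
Reagents that add atoms: acetic acid, CC(=O)O
Why: BF3-promoted Friedel–Crafts/Fries-type C-acylation ortho to a phenolic OH; the two free ring positions of 1 are equivalent and the chelated ketone is deactivated toward a second acylation.

Step 2
Reactants: 2 1-(2,5-dihydroxy-3,4-dimethylphenyl)ethan-1-one
Product: 4 6-hydroxy-2,7,8-trimethyl-4H-chromen-4-one, via β-diketone 3 (not isolated)
Conditions: NaH (5 equiv), EtOAc, THF, reflux; then conc. HCl–AcOH, 90 °C
Reagents that add atoms: ethyl acetate, CCOC(C)=O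
Why: Claisen condensation of the methyl ketone enolate with ethyl acetate gives the β-diketone, and acid-catalysed cyclodehydration through the ortho phenol closes the γ-pyrone ring (classical 2-methylchromone synthesis), the para OH being unable to reach the distal carbonyl.

Step 3
Reactants: 4 6-hydroxy-2,7,8-trimethyl-4H-chromen-4-one
Product: 5 2,7,8-trimethyl-6-{[tri(propan-2-yl)silyl]oxy}-4H-chromen-4-one
Conditions: TIPSCl, imidazole, DMF, rt
Reagents that add atoms: chlorotri(propan-2-yl)silane, CC(C)[Si](Cl)(C(C)C)C(C)C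
Why: Standard O-silylation of a phenol; the aryl TIPS ether should survive the Grignard/copper step, mild acid, MnO2, chlorite and borohydride and is removed by fluoride at the end.

Step 4
Reactants: 6 triethyl phosphonoacetate; 7 5-bromo-2-methylpent-2-ene
Product: 8 ethyl 2-(diethoxyphosphoryl)-6-methylhept-5-enoate (racemic)
Conditions: NaH, THF–DMSO, 0 → 60 °C (slight excess of 6)
Reagents that add atoms: none
Why: SN2 C-alkylation of the stabilised phosphonoacetate anion with a primary bromide; the excess of 6 limits dialkylation and the stereocentre formed is destroyed in step 5.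

Step 5
Reactants: 8 ethyl 2-(diethoxyphosphoryl)-6-methylhept-5-enoate; 9 pent-4-ynal
Product: 10 ethyl (2E)-2-(4-methylpent-3-en-1-yl)hept-2-en-6-ynoate
Conditions: NaH, THF, 0 °C → rt; chromatographic removal of the minor Z isomer
Reagents that add atoms: none
Why: Horner–Wadsworth–Emmons olefination with a stabilised α-alkyl phosphonate should favour the E-enoate (ester trans to the chain, as in the target); the terminal alkyne is inert to the preformed phosphonate anion.

Step 6
Reactants: 10 ethyl (2E)-2-(4-methylpent-3-en-1-yl)hept-2-en-6-ynoate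
Product: 11 (2E)-2-(4-methylpent-3-en-1-yl)hept-2-en-6-yn-1-ol
Conditions: DIBAL-H (2.5 equiv), CH2Cl2, −78 °C; Rochelle salt work-up
Reagents that add atoms: none
Why: DIBAL-H 1,2-reduction of an enoate to the allylic alcohol should leave the alkene geometry, the alkyne and the isolated alkene untouched.

Step 7
Reactants: 11 (2E)-2-(4-methylpent-3-en-1-yl)hept-2-en-6-yn-1-ol
Product: 12 tert-butyl(dimethyl){[(2E)-2-(4-methylpent-3-en-1-yl)hept-2-en-6-yn-1-yl]oxy}silane
Conditions: TBSCl, imidazole, CH2Cl2, rt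
Reagents that add atoms: tert-butyl(chloro)dimethylsilane, CC(C)(C)[Si](C)(C)Cl
Why: Standard silylation of a primary alcohol; the TBS ether masks the future carboxyl carbon against organoaluminium, Appel and Grignard conditions.

Step 8
Reactants: 12 tert-butyl(dimethyl){[(2E)-2-(4-methylpent-3-en-1-yl)hept-2-en-6-yn-1-yl]oxy}silane
Product: 15 (3E,7E)-8-({[tert-butyl(dimethyl)silyl]oxy}methyl)-4,12-dimethyltrideca-3,7,11-trien-1-ol, via alkenylalane 13 (not isolated), via lithium alkenylaluminate 14 (not isolated)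
Conditions: Me3Al (2.5 equiv), Cp2ZrCl2 (0.25 equiv), CH2Cl2, 0 °C → rt; evaporate; hexane, n-BuLi, 0 °C; THF, oxirane, −30 °C → rt; aq. Rochelle salt
Reagents that add atoms: trimethylaluminium, C[Al](C)C; oxirane, C1CO1
Why: Negishi Zr-catalysed syn-carboalumination puts methyl on the internal and aluminium on the terminal alkyne carbon (E-alkenylalane), and the derived lithium aluminate should open oxirane with retention of alkene geometry to give the E-homoallylic alcohol.

Step 9
Reactants: 15 (3E,7E)-8-({[tert-butyl(dimethyl)silyl]oxy}methyl)-4,12-dimethyltrideca-3,7,11-trien-1-ol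
Product: 16 {[(2E,6E)-9-bromo-6-methyl-2-(4-methylpent-3-en-1-yl)nona-2,6-dien-1-yl]oxy}(tert-butyl)dimethylsilane
Conditions: CBr4, PPh3, CH2Cl2, 0 °C
Reagents that add atoms: tetrabromomethane, BrC(Br)(Br)Br
Why: Appel bromination of a primary alcohol under neutral conditions should leave the silyl ether and the trisubstituted alkenes untouched.

Step 10
Reactants: 16 {[(2E,6E)-9-bromo-6-methyl-2-(4-methylpent-3-en-1-yl)nona-2,6-dien-1-yl]oxy}(tert-butyl)dimethylsilane (1.6 equiv); 5 2,7,8-trimethyl-6-{[tri(propan-2-yl)silyl]oxy}-4H-chromen-4-one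
Product: 20 (2S)-2-[(3E,7E)-8-(hydroxymethyl)-4,12-dimethyltrideca-3,7,11-trien-1-yl]-2,7,8-trimethyl-6-{[tri(propan-2-yl)silyl]oxy}-2,3-dihydro-4H-chromen-4-one, via Grignard reagent 17 (not isolated), via silyl enol ether 18 (not isolated), via TBS-protected chromanone 19 (not isolated)
Conditions: 16, Mg, I2 (cat.), Et2O, reflux; added over 2 h to 5, CuBr·SMe2 (10 mol %), Josiphos-type ferrocenyl diphosphine (12 mol %), TMSCl (2 equiv), CH2Cl2, −78 °C; aq. NH4Cl; then CSA (0.2 equiv), MeOH–CH2Cl2, 0 °C → rt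
Reagents that add atoms: none
Why: Proposed new method: Grignard reagent 17 transmetalates to a chiral diphosphine–Cu(I) alkyl, which π-complexes the C2=C3 bond of chromone 5 and adds oxidatively at C2 (the β-carbon of the vinylogous ester), TMSCl trapping the Cu(III) enolate as silyl enol ether 18 so that reductive elimination is fast and the enolate cannot ring-open by retro-oxa-Michael reaction, after which acidic methanolysis releases the ketone and cleaves the primary TBS ether. The closest known reaction types are the Cu/ferrocenyl-diphosphine-catalysed asymmetric conjugate addition of Grignard reagents to 2-unsubstituted chromones and the Cu-catalysed asymmetric 1,4-addition of alkyl-metal reagents to β-substituted cyclic enones that gives quaternary centres. No ring is closed: the pyranone ring is already present and is only saturated at C2–C3. The new quaternary stereocentre C2 is controlled by the chiral ligand on copper alone, which must deliver the alkyl group to the Si face of C2 (small methyl on one side, the flat benzo-fused ring oxygen on the other) to give the 2S configuration. The step needs 1,4- over 1,2-addition and must outrun deprotonation of the 2-methyl group; the vinylogous-ester character of the C4 carbonyl, the soft copper nucleophile, slow addition at −78 °C and the silyl trap should secure this.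

Step 11
Reactants: 20 (2S)-2-[(3E,7E)-8-(hydroxymethyl)-4,12-dimethyltrideca-3,7,11-trien-1-yl]-2,7,8-trimethyl-6-{[tri(propan-2-yl)silyl]oxy}-2,3-dihydro-4H-chromen-4-one
Product: 21 (2E,6E)-6-methyl-2-(4-methylpent-3-en-1-yl)-9-[(2S)-2,7,8-trimethyl-4-oxo-6-{[tri(propan-2-yl)silyl]oxy}-3,4-dihydro-2H-chromen-2-yl]nona-2,6-dienal
Conditions: activated MnO2 (excess), CH2Cl2, rt
Reagents that add atoms: none
Why: MnO2 oxidises only the allylic primary alcohol to the E-enal; the ketone, aryl silyl ether and isolated alkenes should not react.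

Step 12
Reactants: 21 (2E,6E)-6-methyl-2-(4-methylpent-3-en-1-yl)-9-[(2S)-2,7,8-trimethyl-4-oxo-6-{[tri(propan-2-yl)silyl]oxy}-3,4-dihydro-2H-chromen-2-yl]nona-2,6-dienal
Product: 22 (2E,6E)-6-methyl-2-(4-methylpent-3-en-1-yl)-9-[(2S)-2,7,8-trimethyl-4-oxo-6-{[tri(propan-2-yl)silyl]oxy}-3,4-dihydro-2H-chromen-2-yl]nona-2,6-dienoic acid
Conditions: NaClO2, NaH2PO4, 2-methylbut-2-ene (excess), t-BuOH–H2O, 0 °C → rt
Reagents that add atoms: sodium chlorite, [Na+].[O-]Cl=O
Why: Pinnick oxidation converts the enal into the acid without E/Z isomerisation; the alkene scavenger removes HOCl and so protects the other alkenes and the electron-rich arene.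

Step 13
Reactants: 22 (2E,6E)-6-methyl-2-(4-methylpent-3-en-1-yl)-9-[(2S)-2,7,8-trimethyl-4-oxo-6-{[tri(propan-2-yl)silyl]oxy}-3,4-dihydro-2H-chromen-2-yl]nona-2,6-dienoic acid
Product: 23 (2E,6E)-9-[(2S,4RS)-4-hydroxy-2,7,8-trimethyl-6-{[tri(propan-2-yl)silyl]oxy}-3,4-dihydro-2H-chromen-2-yl]-6-methyl-2-(4-methylpent-3-en-1-yl)nona-2,6-dienoic acid
Conditions: NaBH4 (3 equiv), MeOH–THF, 0 °C; aq. citric acid work-up
Reagents that add atoms: none
Why: Borohydride reduction of the aryl ketone; the conjugated carboxylate is not reduced, and the new C4 stereocentre is formed as a mixture that is erased in step 14.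

Step 14
Reactants: 23 (2E,6E)-9-[(2S,4RS)-4-hydroxy-2,7,8-trimethyl-6-{[tri(propan-2-yl)silyl]oxy}-3,4-dihydro-2H-chromen-2-yl]-6-methyl-2-(4-methylpent-3-en-1-yl)nona-2,6-dienoic acid
Product: 24 (2E,6E)-6-methyl-2-(4-methylpent-3-en-1-yl)-9-[(2S)-2,7,8-trimethyl-6-{[tri(propan-2-yl)silyl]oxy}-2H-chromen-2-yl]nona-2,6-dienoic acid
Conditions: p-TsOH·H2O (5 mol %), toluene, 4 Å MS, 50 °C, short time, dark
Reagents that add atoms: none
Why: Acid-catalysed E1 dehydration through the C4 benzylic cation, stabilised by the ortho ring oxygen, gives the conjugated C3=C4 bond; C2 takes no part, so its configuration should be kept.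

Step 15
Reactants: 24 (2E,6E)-6-methyl-2-(4-methylpent-3-en-1-yl)-9-[(2S)-2,7,8-trimethyl-6-{[tri(propan-2-yl)silyl]oxy}-2H-chromen-2-yl]nona-2,6-dienoic acid
Product: 25 (2E,6E)-9-[(2S)-6-hydroxy-2,7,8-trimethyl-2H-chromen-2-yl]-6-methyl-2-(4-methylpent-3-en-1-yl)nona-2,6-dienoic acid
Conditions: TBAF (3 equiv), AcOH (3 equiv), THF, 0 °C → rt, argon, dark; aq. citric acid work-up
Reagents that add atoms: none
Why: Buffered fluoride desilylation of the aryl TIPS ether should release the phenol without touching the chromene, the alkenes or the acid; air and light are excluded because the free 6-hydroxychromene is oxidation- and light-sensitive.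

**Compound list**

1 | 2,3-dimethylbenzene-1,4-diol | Cc1c(C)c(O)ccc1O | starting material
2 | 1-(2,5-dihydroxy-3,4-dimethylphenyl)ethan-1-one | CC(=O)c1cc(O)c(C)c(C)c1O | intermediate
3 | 1-(2,5-dihydroxy-3,4-dimethylphenyl)butane-1,3-dione | CC(=O)CC(=O)c1cc(O)c(C)c(C)c1O | intermediate
4 | 6-hydroxy-2,7,8-trimethyl-4H-chromen-4-one | Cc1cc(=O)c2cc(O)c(C)c(C)c2o1 | intermediate
5 | 2,7,8-trimethyl-6-{[tri(propan-2-yl)silyl]oxy}-4H-chromen-4-one | Cc1cc(=O)c2cc(O[Si](C(C)C)(C(C)C)C(C)C)c(C)c(C)c2o1 | intermediate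
6 | triethyl phosphonoacetate | CCOC(=O)CP(=O)(OCC)OCC | starting material
7 | 5-bromo-2-methylpent-2-ene | CC(C)=CCCBr | starting material
8 | ethyl 2-(diethoxyphosphoryl)-6-methylhept-5-enoate (racemic) | CCOC(=O)C(CCC=C(C)C)P(=O)(OCC)OCC | intermediate
9 | pent-4-ynal | C#CCCC=O | starting material
10 | ethyl (2E)-2-(4-methylpent-3-en-1-yl)hept-2-en-6-ynoate | CCOC(=O)/C(CCC=C(C)C)=C/CCC#C | intermediate
11 | (2E)-2-(4-methylpent-3-en-1-yl)hept-2-en-6-yn-1-ol | OC/C(CCC=C(C)C)=C/CCC#C | intermediate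
12 | tert-butyl(dimethyl){[(2E)-2-(4-methylpent-3-en-1-yl)hept-2-en-6-yn-1-yl]oxy}silane | CC(C)(C)[Si](C)(C)OC/C(CCC=C(C)C)=C/CCC#C | intermediate
13 | [(1E,5E)-6-({[tert-butyl(dimethyl)silyl]oxy}methyl)-2,10-dimethylundeca-1,5,9-trien-1-yl](dimethyl)alumane | C[Al](C)/C=C(\C)CC/C=C(/CO[Si](C)(C)C(C)(C)C)CCC=C(C)C | intermediate
14 | lithium butyl[(1E,5E)-6-({[tert-butyl(dimethyl)silyl]oxy}methyl)-2,10-dimethylundeca-1,5,9-trien-1-yl]dimethylaluminate | [Li+].CCCC[Al-](C)(C)/C=C(\C)CC/C=C(/CO[Si](C)(C)C(C)(C)C)CCC=C(C)C | intermediate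
15 | (3E,7E)-8-({[tert-butyl(dimethyl)silyl]oxy}methyl)-4,12-dimethyltrideca-3,7,11-trien-1-ol | OCC/C=C(\C)CC/C=C(/CO[Si](C)(C)C(C)(C)C)CCC=C(C)C | intermediate
16 | {[(2E,6E)-9-bromo-6-methyl-2-(4-methylpent-3-en-1-yl)nona-2,6-dien-1-yl]oxy}(tert-butyl)dimethylsilane | BrCC/C=C(\C)CC/C=C(/CO[Si](C)(C)C(C)(C)C)CCC=C(C)C | intermediate
17 | [(3E,7E)-8-({[tert-butyl(dimethyl)silyl]oxy}methyl)-4,12-dimethyltrideca-3,7,11-trien-1-yl]magnesium bromide | Br[Mg]CC/C=C(\C)CC/C=C(/CO[Si](C)(C)C(C)(C)C)CCC=C(C)C | intermediate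
18 | {[(2S)-2-[(3E,7E)-8-({[tert-butyl(dimethyl)silyl]oxy}methyl)-4,12-dimethyltrideca-3,7,11-trien-1-yl]-2,7,8-trimethyl-4-[(trimethylsilyl)oxy]-2H-chromen-6-yl]oxy}tri(propan-2-yl)silane | CC(C)=CCC/C(CO[Si](C)(C)C(C)(C)C)=C\CC/C(C)=C/CC[C@@]1(C)C=C(O[Si](C)(C)C)c2cc(O[Si](C(C)C)(C(C)C)C(C)C)c(C)c(C)c2O1 | intermediate
19 | (2S)-2-[(3E,7E)-8-({[tert-butyl(dimethyl)silyl]oxy}methyl)-4,12-dimethyltrideca-3,7,11-trien-1-yl]-2,7,8-trimethyl-6-{[tri(propan-2-yl)silyl]oxy}-2,3-dihydro-4H-chromen-4-one | CC(C)=CCC/C(CO[Si](C)(C)C(C)(C)C)=C\CC/C(C)=C/CC[C@@]1(C)CC(=O)c2cc(O[Si](C(C)C)(C(C)C)C(C)C)c(C)c(C)c2O1 | intermediate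
20 | (2S)-2-[(3E,7E)-8-(hydroxymethyl)-4,12-dimethyltrideca-3,7,11-trien-1-yl]-2,7,8-trimethyl-6-{[tri(propan-2-yl)silyl]oxy}-2,3-dihydro-4H-chromen-4-one | CC(C)=CCC/C(CO)=C\CC/C(C)=C/CC[C@@]1(C)CC(=O)c2cc(O[Si](C(C)C)(C(C)C)C(C)C)c(C)c(C)c2O1 | intermediate
21 | (2E,6E)-6-methyl-2-(4-methylpent-3-en-1-yl)-9-[(2S)-2,7,8-trimethyl-4-oxo-6-{[tri(propan-2-yl)silyl]oxy}-3,4-dihydro-2H-chromen-2-yl]nona-2,6-dienal | CC(C)=CCC/C(C=O)=C\CC/C(C)=C/CC[C@@]1(C)CC(=O)c2cc(O[Si](C(C)C)(C(C)C)C(C)C)c(C)c(C)c2O1 | intermediate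
22 | (2E,6E)-6-methyl-2-(4-methylpent-3-en-1-yl)-9-[(2S)-2,7,8-trimethyl-4-oxo-6-{[tri(propan-2-yl)silyl]oxy}-3,4-dihydro-2H-chromen-2-yl]nona-2,6-dienoic acid | CC(C)=CCC/C(C(=O)O)=C\CC/C(C)=C/CC[C@@]1(C)CC(=O)c2cc(O[Si](C(C)C)(C(C)C)C(C)C)c(C)c(C)c2O1 | intermediate
23 | (2E,6E)-9-[(2S,4RS)-4-hydroxy-2,7,8-trimethyl-6-{[tri(propan-2-yl)silyl]oxy}-3,4-dihydro-2H-chromen-2-yl]-6-methyl-2-(4-methylpent-3-en-1-yl)nona-2,6-dienoic acid | CC(C)=CCC/C(C(=O)O)=C\CC/C(C)=C/CC[C@@]1(C)CC(O)c2cc(O[Si](C(C)C)(C(C)C)C(C)C)c(C)c(C)c2O1 | intermediate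
24 | (2E,6E)-6-methyl-2-(4-methylpent-3-en-1-yl)-9-[(2S)-2,7,8-trimethyl-6-{[tri(propan-2-yl)silyl]oxy}-2H-chromen-2-yl]nona-2,6-dienoic acid | CC(C)=CCC/C(C(=O)O)=C\CC/C(C)=C/CC[C@@]1(C)C=Cc2cc(O[Si](C(C)C)(C(C)C)C(C)C)c(C)c(C)c2O1 | intermediate
25 | (2E,6E)-9-[(2S)-6-hydroxy-2,7,8-trimethyl-2H-chromen-2-yl]-6-methyl-2-(4-methylpent-3-en-1-yl)nona-2,6-dienoic acid | CC(C)=CCC/C(=C\CC/C(C)=C/CC[C@@]1(C)C=Cc2cc(O)c(C)c(C)c2O1)C(=O)O | target

**Summary**

Total step count: 15.
Longest linear sequence: 12 steps (steps 4–15, from 6 and 7 to 25); the chromone branch (steps 1–3) joins at step 10.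

Steps most likely to fail:

1. Step 10 (bears the label "Proposed new method:"). The catalysed 1,4-addition at the fully substituted C2 may be too slow, so that uncatalysed 1,2-addition or deprotonation of the 2-methyl group takes over, or the catalyst may discriminate the two faces of C2 poorly. The fallback uses known chemistry and sets out from 16 and 5. Grignard reagent 17 is converted with CuI into the organocopper reagent and added to 5 in the presence of BF3·OEt2 (THF, −78 °C; Lewis-acid-assisted organocopper conjugate addition to a β,β-disubstituted enone), which should give the racemic silyl-protected chromanone F1. CSA/MeOH then gives the racemic hydroxy ketone F2, and preparative chiral-phase SFC of F2 separates the enantiomers and returns to the route at 20.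

2. Step 8. The alkenyl group may transfer poorly from the aluminate to oxirane (competing butyl or methyl transfer, oligomerisation of oxirane), and the Lewis-basic silyl ether may slow the carbometalation. The fallback sets out from 12. Alkenylalane 13 is generated as in step 8 but is cross-coupled with vinyl bromide (Pd(PPh3)4 cat., ZnCl2, THF, rt) to give the triene tert-butyl(dimethyl){[(2E,6E)-6-methyl-2-(4-methylpent-3-en-1-yl)nona-2,6,8-trien-1-yl]oxy}silane F3. 9-BBN should hydroborate only the terminal vinyl group of F3 to give the alkylborane F4, and NaOH/H2O2 oxidation returns to the route at 15.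

3. Step 5. The olefination may give insufficient E-selectivity and an inseparable isomer mixture. The fallback sets out from 9 and fixes the geometry in two stereodefined events. Wittig olefination with ethyl bromo(triphenyl-λ5-phosphanylidene)acetate (CH2Cl2, rt) should give ethyl (2Z)-2-bromohept-2-en-6-ynoate F5, with the ester already trans to the chain. A Negishi coupling of F5 with (4-methylpent-3-en-1-yl)zinc bromide F6 (from 7, Zn, LiCl, THF; Pd(dppf)Cl2 cat.) should replace bromine with retention and return to the route at 10.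

Further compounds
F1 | step 10 | rac-2-[(3E,7E)-8-({[tert-butyl(dimethyl)silyl]oxy}methyl)-4,12-dimethyltrideca-3,7,11-trien-1-yl]-2,7,8-trimethyl-6-{[tri(propan-2-yl)silyl]oxy}-2,3-dihydro-4H-chromen-4-one | CC(C)=CCC/C(CO[Si](C)(C)C(C)(C)C)=C\CC/C(C)=C/CCC1(C)CC(=O)c2cc(O[Si](C(C)C)(C(C)C)C(C)C)c(C)c(C)c2O1
F2 | step 10 | rac-2-[(3E,7E)-8-(hydroxymethyl)-4,12-dimethyltrideca-3,7,11-trien-1-yl]-2,7,8-trimethyl-6-{[tri(propan-2-yl)silyl]oxy}-2,3-dihydro-4H-chromen-4-one | CC(C)=CCC/C(CO)=C\CC/C(C)=C/CCC1(C)CC(=O)c2cc(O[Si](C(C)C)(C(C)C)C(C)C)c(C)c(C)c2O1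
F3 | step 8 | tert-butyl(dimethyl){[(2E,6E)-6-methyl-2-(4-methylpent-3-en-1-yl)nona-2,6,8-trien-1-yl]oxy}silane | C=C/C=C(\C)CC/C=C(/CO[Si](C)(C)C(C)(C)C)CCC=C(C)C
F4 | step 8 | 9-[(3E,7E)-8-({[tert-butyl(dimethyl)silyl]oxy}methyl)-4,12-dimethyltrideca-3,7,11-trien-1-yl]-9-borabicyclo[3.3.1]nonane | C1CC2CCCC(C1)B2CC/C=C(\C)CC/C=C(/CO[Si](C)(C)C(C)(C)C)CCC=C(C)C
F5 | step 5 | ethyl (2Z)-2-bromohept-2-en-6-ynoate | CCOC(=O)/C(Br)=C/CCC#C
F6 | step 5 | (4-methylpent-3-en-1-yl)zinc bromide | CC(C)=CCC[Zn]Br
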